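(The numbers in the tables are simulated on assumed constants; the scatter is artificial.)

No constant is given, so we read them from the runs.

| setting | ochre | red | amber | teal | larch | ash | cedar |
|---|---|---|---|---|---|---|---|
| starting material | 0.020 M | 0.020 M | 0.020 M | 0.030 M | 0.020 M (fed, over 1.00 h) | 0.020 M | 0.020 M |
| protic impurity | 10 mM | 10 mM | 10 mM | 10 mM | 10.0 mM | 10.0 mM | 10.0 mM |
| enzyme | 2 µM | 2.8 µM | 4.4 µM | 2 µM | 2.0 µM | 2.0 µM | 2.0 µM |
| remark | run made earlier | run made earlier | run made earlier | run made earlier | all but starting material at the start; starting material goes in evenly over 1.00 h, the run ends at 1.0 h | a single well-mixed tank run continuously and read at steady state, 1.0 h in it on average | a closed flask charged with all of it at once and left for 1.0 h |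
| time |  |  |  |  | 1.0 h |  | 1.0 h |

| run | time / min | product / % | starting material / % |
|---|---|---|---|
| ochre | 6.00 | 95.2 | 0.6 |
| ochre | 12.0 | 96.0 | 0.2 |
| ochre | 20.0 | 95.7 | 0.2 |
| ochre | 25.0 | 95.7 | 0.3 |
| ochre | 30.0 | 95.9 | 0 |
| ochre | 40.0 | 96.1 | 0.1 |
| red | 4.00 | 96.3 | 1.1 |
| red | 6.00 | 96.8 | 0.5 |
| red | 10.0 | 96.8 | 0.3 |
| red | 20.0 | 97.1 | 0 |
| red | 30.0 | 97.1 | 0 |
| red | 50.0 | 97.2 | 0 |
| amber | 8.00 | 97.8 | 0 |
| amber | 15.0 | 98.1 | 0 |
| amber | 25.0 | 98.2 | 0 |
| amber | 30.0 | 98.1 | 0.2 |
| amber | 40.0 | 98.2 | 0 |
| amber | 50.0 | 97.5 | 0.1 |
| teal | 4.00 | 94.6 | 1.8 |
| teal | 8.00 | 95.9 | 0.7 |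
| teal | 15.0 | 96.1 | 0 |
| teal | 25.0 | 96.4 | 0 |
| teal | 50.0 | 96.4 | 0 |

(each reading ± 0.3 percentage points)

- the stated concentrations are those of everything mixed, before any reaction; amounts are the same in each set-up
- candidate steps: starting material + protic impurity -> quenched substrate; starting material + enzyme -> product + enzyme
- the feed brings no volume worth counting
- the earlier runs were made in a closed, stirred flask

* the set-up with the highest amount of product at the outlet or at the end, in percent of the starting material put in ("none" if the first two lie within 2 percentage points) (larch / ash / cedar / none)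
* amount of product at the outlet or at the end, in percent of the starting material put in, larch
* amount of product at the outlet or at the end, in percent of the starting material put in, ash
* amount of product at the outlet or at the end, in percent of the starting material put in, cedar

In the red run starting material falls from 1.1% at 4.00 min to 0.5% at 6.00 min, a ratio of 2.20 where the inverse square of time gives 2.25. Each of these readings carries a scatter of 0.3 percentage points, so this is a hint and no proof; on it we take the product step to go with [starting material] to the power 1.50, and the quench with its first power. Product rate over quench rate then grows as the square root of [starting material].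

The reciprocal root of the fraction left, less 1, should rise steadily with time. The ochre, red and teal tails, scaled to ochre, give a slope κ of 1.56 /min. Ochre's plateau shows a loss of 4.15%, and integrating the square-root ratio makes this 2 times the starting ratio, 0.0207. Cedar should give 95.8%.

In larch, consumption outpaces the feed, so [starting material] stands low. The Damköhler number, 2κ times 1.00 h, is 187; the level is one over this number to the power 0.667, 3.06% of the charge. There the ratio rises to 0.119: quench rate over product rate at the level the feed holds, the standing ratio. Ash, with 1.0 h on average, has the same balance. Both read 86.7%, 9.1 points under cedar, beyond the margin. One number is nearly enough: by this estimate the quench spends 2.06 mM of 10.0 mM protic impurity, which the standing ratio does not count, so we read our product figure as low.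

The forecast gave 94.2%, 94.4% and 96%, hence none, holding that “selectivity doesn't depend on substrate”. The simulation gives 88.0% for larch, 88.7% for ash and 95.9% for cedar, so cedar.

    starting material + protic impurity → quenched substrate (k = 5.30 /M/min)
    starting material + enzyme → product + enzyme, rate k2*[starting material]^1.5*[enzyme]/(1 + ([starting material]/Kh2)^1.5) (26.0 mM, k = 1.60 × 10⁵ /M^1.5/s)

Larch's quench over product is 0.101, below our 0.119. Scaling 0.119 back to the charged level and down to 0.0060 M protic impurity gives a flask otherwise like cedar a loss of 2.50%; that flask shows 2.49% quenched substrate. Cedar has come to rest: at 10.0 h it still reads 95.9%. Larch has not: 3.17% starting material stands at 1.0 h, and by 10.0 h that is 0%, with product up from 88.0% to 90.7%.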